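**Plan**

1. Retrosynthesis: the pyridine is taken back to its 1,4-dihydro form, and that ring is cut at N1–C2, N1–C6, C3–C4 and C4–C5. This leaves ammonia, a one-carbon unit for C4 and two linear C12 pieces.
2. Enabling feature: with the ring numbered N1, C3 (decyl) and C5 (decanoyl), C2–C3–decyl is an unbranched twelve-carbon aldehyde and C6–C5–C(=O)–nonyl is an unbranched twelve-carbon 3-oxoaldehyde. The two chains touch only through C4 and N1, and C2, C4 and C6 carry hydrogen only.
3. Forward: 2-undecanone 1 and N,N-dimethylformamide dimethyl acetal 2 give enaminone 3, the masked 3-oxoaldehyde chain.
4. Dodecanal 4 and formaldehyde 5 are first joined in the flask to the α-methylene aldehyde 6. Then 3 and NH4OAc are added, and via 7 and 8 the only ring closes as the 1,4-dihydropyridine 9.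
5. MnO2 dehydrogenates 9 to the target 10.
6. Stereochemistry: the target is achiral. The E double bond of 3 is the thermodynamic one and disappears in the ring.

Key step: step 2

Remark: formaldehyde is used as its 37% aqueous solution. A 1,4-dihydropyridine with a single acyl group is expected to be air- and acid-sensitive, so 9 is carried into step 3 as the crude product under argon.

**Step 1**
Reactants: 1 2-undecanone; 2 N,N-dimethylformamide dimethyl acetal
Product: 3 (E)-1-(dimethylamino)dodec-1-en-3-one
Conditions: 2 (3 equiv), neat, 110 °C, MeOH distilled off
Reagents that add atoms: none
Why: Aminomethylenation of a methyl ketone with an amide acetal (enolate addition to the methoxyiminium ion, then loss of methanol) should take place at the unhindered methyl group rather than at the C3 methylene and give the conjugated E-enaminone as the thermodynamic isomer.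

**Step 2**
Reactants: 3 (E)-1-(dimethylamino)dodec-1-en-3-one; 4 dodecanal; 5 formaldehyde (37% aqueous solution)
Product: 9 1-(5-decyl-1,4-dihydropyridin-3-yl)decan-1-one, via 2-methylidenedodecanal 6 (not isolated), via (Z)-1-aminododec-1-en-3-one 7 (not isolated), via open-chain Michael adduct 8 (not isolated)
Conditions: 4, 5 (1.0 equiv), pyrrolidine (10 mol%), EtCO2H (10 mol%), i-PrOH, 45 °C; then 3 (1.1 equiv), NH4OAc (3 equiv), AcOH, 60 °C, Ar; extractive work-up under Ar, used crude
Reagents that add atoms: ammonium acetate, CC(=O)[O-].[NH4+]
Why: Pyrrolidinium propionate converts 4 and 5 into the α-methylene aldehyde 6 by Mannich addition and β-elimination of the amine (C3–C4), so that neither free formaldehyde nor enolisable aldehyde should be left when the nitrogen components are added. Ammonium acetate then exchanges the dimethylamino group of 3 for NH2 (N1–C6) to give 7, whose nucleophilic α-carbon adds in Michael fashion to the exocyclic methylene carbon of 6 (C4–C5) to give 8. The enaminone nitrogen of 8 closes the six-membered ring by 6-exo-trig attack on the aldehyde carbon (N1–C2), and loss of water across C2–C3 leaves the 1,4-dihydropyridine 9. The closest known reaction type is the Hantzsch dihydropyridine synthesis in its stepwise form, in which a preformed acceptor is annulated with a β-aminoenone, as in the preparation of 5-alkyl-3-acylpyridines and 5-alkylnicotinates from 2-alkylacroleins; the first stage is the amine-catalysed α-methylenation of aldehydes with aqueous formaldehyde. No stereocentre is set, since the one at C3 of 8 is formed as a racemate and is erased by the dehydration. The step needs cross-selectivity over the 3,5-didecanoyl and the Chichibabin trialkyl series, which is secured by the order of addition and by the substrates: 6 can no longer enolise at its α-carbon and acts only as acceptor, 7 reacts only at its α-carbon and nitrogen, neither chain carries a group that could end up on C2, C4 or C6, and the reverse orientation of the annulation would lead to the same pyridine after step 3.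

**Step 3**
Reactants: 9 1-(5-decyl-1,4-dihydropyridin-3-yl)decan-1-one
Product: 10 1-(5-decylpyridin-3-yl)decan-1-one
Conditions: activated MnO2 (10 equiv), CH2Cl2, rt, Ar; filtration through Celite
Reagents that add atoms: none
Why: Oxidative aromatisation of a Hantzsch-type 1,4-dihydropyridine with MnO2 is driven by formation of the pyridine sextet and should leave the ketone and both alkyl chains untouched at room temperature.

**Compound list**

1 | 2-undecanone | CCCCCCCCCC(C)=O | starting material
2 | N,N-dimethylformamide dimethyl acetal | COC(OC)N(C)C | starting material
3 | (E)-1-(dimethylamino)dodec-1-en-3-one | CCCCCCCCCC(=O)/C=C/N(C)C | intermediate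
4 | dodecanal | CCCCCCCCCCCC=O | starting material
5 | formaldehyde (used as 37% aqueous solution) | C=O | starting material
6 | 2-methylidenedodecanal (2-decylacrolein) | C=C(CCCCCCCCCC)C=O | intermediate
7 | (Z)-1-aminododec-1-en-3-one | CCCCCCCCCC(=O)/C=C\N | intermediate
8 | (Z)-4-(aminomethylidene)-2-decyl-5-oxotetradecanal, racemic at C2 (open-chain Michael adduct) | CCCCCCCCCCC(C=O)C/C(=C/N)C(=O)CCCCCCCCC | intermediate
9 | 1-(5-decyl-1,4-dihydropyridin-3-yl)decan-1-one | CCCCCCCCCCC1=CNC=C(C(=O)CCCCCCCCC)C1 | intermediate
10 | 1-(5-decylpyridin-3-yl)decan-1-one | CCCCCCCCCCc1cncc(C(=O)CCCCCCCCC)c1 | target

**Step count**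

Total: 3 steps. Longest linear sequence: 3 steps (1 → 3 → 9 → 10).

**Steps most likely to fail**

Step 2. The α-methylenation may stop short, or the α-methylene aldehyde may oligomerise under the amine catalyst. Left-over formaldehyde and dodecanal would then be drained by the enaminone and by ammonia into the symmetrical 3,5-diacyl and trialkyl pyridine series, and the cross-annulation would be starved. The fallback sets out from 4 and 3 and comes back at 9, with both partners purified and no formaldehyde or free ammonia in the ring-forming flask. Dodecanal 4 would be treated with dimethylmethylideneammonium iodide and Et3N in CH2Cl2 to give the Mannich base 2-[(dimethylamino)methyl]dodecanal F1. F1 loses dimethylamine on warming to give 6, which is purified by rapid chromatography. Separately, 3 would be stirred with NH3 in MeOH and the primary enaminone 7 isolated. The two partners would then be joined in EtOH with catalytic AcOH at 50 °C under argon, a two-component β-aminoenone/2-alkylacrolein annulation, to return to the route at 9.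

Step 3. The mono-acyl dihydropyridine may be lost before or during oxidation through acid-promoted tautomerisation, hydration of the C2–C3 enamine or disproportionation on isolation, or through adsorption on the large excess of MnO2, so that dehydrogenation stays incomplete. The fallback sets out from 4, uses 3, and comes back at 10 without passing through the dihydro level, because C4 is brought in at the formyl oxidation state. Dodecanal 4 would be converted with HC(OMe)3 and catalytic TsOH in MeOH into 1,1-dimethoxydodecane F2. Vilsmeier formylation of F2 (POCl3, DMF, 70 °C, then aqueous K2CO3) should give (E)-2-[(dimethylamino)methylidene]dodecanal F3. Cyclocondensation of F3 with 3 and NH4OAc in AcOH at 100 °C, the known pyridine synthesis from a 3-aminoacrolein and a β-aminoenone, should aromatise by loss of dimethylamine and water and deliver 10 directly.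

Step 1. Aminomethylenation of an unactivated dialkyl ketone may be slow, with competing condensation at the C3 methylene group and thermal loss of the reagent. The fallback sets out from 1 and comes back at 3, with the regiochemistry fixed by kinetic deprotonation. Ketone 1 would be deprotonated at the methyl group with LiN(i-Pr)2 in THF at −78 °C, and the enolate formylated with 2,2,2-trifluoroethyl formate to give 3-oxododecanal, drawn as its enol (Z)-1-hydroxydodec-1-en-3-one F4. Condensation of F4 with Me2NH (THF solution, MeOH, rt) should give 3.

**Further compounds**

F1 | step 2 | 2-[(dimethylamino)methyl]dodecanal (racemic) | CCCCCCCCCCC(CN(C)C)C=O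
F2 | step 3 | 1,1-dimethoxydodecane | CCCCCCCCCCCC(OC)OC
F3 | step 3 | (E)-2-[(dimethylamino)methylidene]dodecanal | O=C/C(CCCCCCCCCC)=C/N(C)C
F4 | step 1 | (Z)-1-hydroxydodec-1-en-3-one | CCCCCCCCCC(=O)/C=C\O
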